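**Strategy.** Ring locants: C1 (methyl-bearing alkene carbon), C4 (isopropyl), C5 (ester carbinol), C7 (tertiary carbinol). Everything rests on an imaginary C2–C7 bond. It folds C2–C7 of the ten-membered ring into a cyclohexene that already contains the cis C3=C4 alkene. C1/C10 and C8/C9 then become an isopropenyl group on C2 and a vinyl group on C7. The precursor is this trans-2-isopropenyl-1-vinylcyclohex-3-en-1-ol, with the C5 silyl ether as its only lasting stereocentre. Its anionic oxy-Cope rearrangement breaks C2–C7, forms C9–C10, sets the E C1=C2 alkene and delivers the ten-membered dienone with its ketone at C7, all in one operation. Chelate-guided methyl addition and acylation finish the synthesis.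

Key step: step 8

**Conventions and assumption.**
- The locants C1–C10 are used for every intermediate.
- Read from the target SMILES: C5 is S, C7 is S (C5–O and C7–O cis on the ring), C1=C2 is E, C3=C4 is Z.
- Assumption: 1 is bought as the single (S) enantiomer. Its carbinol carbon becomes C7 and only relays chirality to C2 and C5 before it is oxidised.

**Design choices.**
- Oxygen is placed on C5 while the ring is still an enone, where only one kinetic enolate exists.
- The cuprate enolate is triflated in the same flask, so the position of the future C3=C4 alkene never depends on regioselective enolisation.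
- The precursor is made on purpose as the (1S,2R,5S) isomer. C5–OTIPS is cis to the isopropenyl group, so it is pseudoaxial in the half-chair that holds vinyl and isopropenyl equatorial. This relieves allylic strain with the C4 isopropyl group, so C5 biases the ring towards the reactive conformer. One step earlier the same group shields the lower face of the C7 ketone.
- TIPS is kept at C5 because C5–O and the C7 alkoxide are 1,3-cis, and O-to-O silyl transfer must stay slow. Any transfer would be reversible and would be drained by the rearrangement.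

Step 1
Reactants: 1 (S)-4-(tert-butyldimethylsilyloxy)cyclohex-2-en-1-one
Product: 3 (4S,6S)-4-(tert-butyldimethylsilyloxy)-6-hydroxycyclohex-2-en-1-one, via sodium dienolate 2 (not isolated)
Conditions: NaN(SiMe3)2, THF, −78 °C; 2-(phenylsulfonyl)-3-phenyloxaziridine, −78 °C; AcOH quench
Reagents that add atoms: 2-(phenylsulfonyl)-3-phenyloxaziridine (Davis oxaziridine), O=S(=O)(c1ccccc1)N1OC1c1ccccc1
Why: Kinetic deprotonation of an enone can only give the cross-conjugated alpha-prime enolate, and Davis enolate hydroxylation should proceed by axial attack on the face away from the C7 silyloxy group, which sets C5 as S (1,3-trans to OTBS); any minor epimer is removed by chromatography here.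

Step 2
Reactants: 3 (4S,6S)-4-(tert-butyldimethylsilyloxy)-6-hydroxycyclohex-2-en-1-one
Product: 4 (4S,6S)-4-(tert-butyldimethylsilyloxy)-6-(triisopropylsilyloxy)cyclohex-2-en-1-one
Conditions: TIPSOTf, 2,6-lutidine, CH2Cl2, −78 → 0 °C
Reagents that add atoms: triisopropylsilyl triflate, CC(C)[Si](OS(=O)(=O)C(F)(F)F)(C(C)C)C(C)C
Why: Silyl triflate O-silylation with a weak hindered base is fast at low temperature, so the epimerisable C5 centre is not disturbed, and TIPS is orthogonal to TBS in step 5 and slow to migrate in step 8.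

Step 3
Reactants: 4 (4S,6S)-4-(tert-butyldimethylsilyloxy)-6-(triisopropylsilyloxy)cyclohex-2-en-1-one; 5 2-bromopropene
Product: 9 (3R,4S,6S)-4-(tert-butyldimethylsilyloxy)-3-(prop-1-en-2-yl)-6-(triisopropylsilyloxy)cyclohex-1-en-1-yl trifluoromethanesulfonate, via 2-propenyllithium 6 (not isolated), via lithium di(2-propenyl)cuprate 7 (not isolated), via lithium enolate 8 (not isolated)
Conditions: 5, t-BuLi (2 equiv per 5), Et2O, −78 °C; CuI (0.5 equiv per RLi), −78 → −40 °C; 4, −78 °C; N-(5-chloro-2-pyridyl)bis(trifluoromethanesulfonimide), THF, −78 → 0 °C; aq NH4Cl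
Reagents that add atoms: 2-bromopropene (compound 5), C=C(C)Br; N-(5-chloro-2-pyridyl)bis(trifluoromethanesulfonimide) (Comins' reagent), O=S(=O)(N(c1ccc(Cl)cn1)S(=O)(=O)C(F)(F)F)C(F)(F)F
Why: Gilman cuprate 1,4-addition to a 4-silyloxycyclohexenone occurs anti to the neighbouring OTBS group and sets C2 (R), and trapping the regiodefined enolate with Comins' reagent fixes the enol triflate, and so the later ring alkene, at C3=C4.

Step 4
Reactants: 9 (3R,4S,6S)-4-(tert-butyldimethylsilyloxy)-3-(prop-1-en-2-yl)-6-(triisopropylsilyloxy)cyclohex-1-en-1-yl trifluoromethanesulfonate; 10 isopropylzinc bromide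
Product: 11 tert-butyl{[(1S,2R,5S)-4-isopropyl-2-(prop-1-en-2-yl)-5-(triisopropylsilyloxy)cyclohex-3-en-1-yl]oxy}dimethylsilane
Conditions: PdCl2(dppf)·CH2Cl2 (5 mol%), THF, 23 → 45 °C
Reagents that add atoms: isopropylzinc bromide (compound 10), CC(C)[Zn]Br
Why: In this Negishi coupling of an alkenyl triflate with a secondary alkylzinc halide, the wide bite angle of dppf makes reductive elimination faster than beta-hydride elimination, so isopropyl should be transferred unrearranged and no stereocentre is touched.

Step 5
Reactants: 11 tert-butyl{[(1S,2R,5S)-4-isopropyl-2-(prop-1-en-2-yl)-5-(triisopropylsilyloxy)cyclohex-3-en-1-yl]oxy}dimethylsilane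
Product: 12 (1S,2R,5S)-4-isopropyl-2-(prop-1-en-2-yl)-5-(triisopropylsilyloxy)cyclohex-3-en-1-ol
Conditions: camphorsulfonic acid (10 mol%), MeOH/CH2Cl2 1:1, 0 °C
Reagents that add atoms: none
Why: Acid-catalysed methanolysis of silyl ethers is governed by bulk at silicon, so the C7 TBS ether should be cleaved well before the more hindered C5 TIPS ether (standard TBS/TIPS differentiation).

Step 6
Reactants: 12 (1S,2R,5S)-4-isopropyl-2-(prop-1-en-2-yl)-5-(triisopropylsilyloxy)cyclohex-3-en-1-ol
Product: 13 (2R,5S)-4-isopropyl-2-(prop-1-en-2-yl)-5-(triisopropylsilyloxy)cyclohex-3-en-1-one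
Conditions: Dess–Martin periodinane, NaHCO3, CH2Cl2, 0 °C; short cold filtration, used at once
Reagents that add atoms: none
Why: Dess–Martin oxidation runs at neutral pH and low temperature, which matters because C2–H of the product is alpha to the ketone and doubly allylic and the C5 silyloxy group is beta to it.

Step 7
Reactants: 13 (2R,5S)-4-isopropyl-2-(prop-1-en-2-yl)-5-(triisopropylsilyloxy)cyclohex-3-en-1-one; 14 vinylmagnesium bromide
Product: 16 (1S,2R,5S)-4-isopropyl-2-(prop-1-en-2-yl)-5-(triisopropylsilyloxy)-1-vinylcyclohex-3-en-1-ol, via vinylcerium dichloride 15 (not isolated)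
Conditions: anhydrous CeCl3, 14, THF, −78 °C, 1 h; 13, −78 °C; aq NH4Cl
Reagents that add atoms: vinylmagnesium bromide (compound 14), C=C[Mg]Br
Why: Organocerium 1,2-addition is nucleophilic but barely basic and so suits easily enolised beta,gamma-unsaturated ketones, and the vinyl group should enter from the face opposite both the C2 isopropenyl group and the pseudoaxial C5 OTIPS group, which sets C7 with vinyl trans to isopropenyl.

Step 8
Reactants: 16 (1S,2R,5S)-4-isopropyl-2-(prop-1-en-2-yl)-5-(triisopropylsilyloxy)-1-vinylcyclohex-3-en-1-ol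
Product: 19 (5E,7Z,9S)-8-isopropyl-5-methyl-9-(triisopropylsilyloxy)cyclodeca-5,7-dien-1-one, via potassium alkoxide 17 (not isolated), via potassium enolate 18 (not isolated)
Conditions: KH (oil-free), 18-crown-6, THF, 0 → 23 °C; cannula transfer into AcOH/THF at −78 °C
Reagents that add atoms: none
Why: KH turns 16 into alkoxide 17, whose oxyanion weakens the doubly allylic C2–C7 bond so that it breaks while C9–C10 forms in a concerted [3,3] shift, an anionic oxy-Cope rearrangement of a trans-1,2-dialkenylcyclohexanol that is a known four-carbon ring expansion, also for cyclohexenols. The ten-membered ring arises by ring expansion and not by end-to-end closure, since the only new sigma bond forms inside a six-centre chair array held together by the six-membered ring, which opens as that bond forms. No stereocentre is created (C2 and C7 become trigonal, C5 is untouched); the E geometry of C1=C2 follows from the chair with vinyl and isopropenyl both equatorial, in which C3 ends up trans to C10, and the Z C3=C4 bond is carried over from the cyclohexene. The step needs periselectivity for the isopropenyl group over the ring alkene: a shift through C3=C4 would require an axial vinyl group and bonding at fully substituted C4, and the half-chair that allows it is disfavoured because it presses the C5 OTIPS group against the isopropyl group. Enolate 18 is formed only towards C8 and KH leaves no conjugate acid in solution, so the enolate should not move to C6 and expel the silyloxy group before the inverse quench into cold acid.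

Step 9
Reactants: 19 (5E,7Z,9S)-8-isopropyl-5-methyl-9-(triisopropylsilyloxy)cyclodeca-5,7-dien-1-one
Product: 20 (5E,7Z,9S)-9-hydroxy-8-isopropyl-5-methylcyclodeca-5,7-dien-1-one
Conditions: HF·pyridine, excess pyridine, THF, 0 → 23 °C (polyethylene vessel)
Reagents that add atoms: none
Why: Pyridine-buffered HF is the usual fluoride desilylation for beta-silyloxy ketones, because it is too weakly basic for elimination or retro-aldol cleavage and too weakly acidic to ionise the dienylic C5–O bond.

Step 10
Reactants: 20 (5E,7Z,9S)-9-hydroxy-8-isopropyl-5-methylcyclodeca-5,7-dien-1-one; 21 methylmagnesium bromide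
Product: 23 (1S,3S,4Z,6E)-4-isopropyl-1,7-dimethylcyclodeca-4,6-diene-1,3-diol, via magnesium chelate 22 (not isolated)
Conditions: MeMgBr (4 equiv, Et2O solution), CH2Cl2, −78 → −40 °C; aq NH4Cl
Reagents that add atoms: methylmagnesium bromide (compound 21), C[Mg]Br
Why: The first equivalent forms the C5 magnesium alkoxide, which binds the C7 carbonyl in a six-membered chelate that turns both oxygens to the same face of the ten-membered ring, and the second equivalent can reach C7 only from outside the ring, so C7–O should stay cis to C5–O (7S), as in 1,3-chelation-controlled Grignard additions to beta-hydroxy ketones that give syn diols.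

Step 11
Reactants: 23 (1S,3S,4Z,6E)-4-isopropyl-1,7-dimethylcyclodeca-4,6-diene-1,3-diol; 24 4-acetoxybenzoyl chloride
Product: 25 (1S,2Z,4E,9S)-9-hydroxy-2-isopropyl-5,9-dimethylcyclodeca-2,4-dien-1-yl 4-acetoxybenzoate
Conditions: Et3N, DMAP (cat.), CH2Cl2, 0 → 23 °C
Reagents that add atoms: 4-acetoxybenzoyl chloride (compound 24), CC(=O)Oc1ccc(cc1)C(=O)Cl
Why: DMAP-catalysed acylation distinguishes the secondary C5 alcohol from the tertiary C7 alcohol on steric grounds, and C5 keeps its configuration because its C–O bond is not touched.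

Step 12
Reactants: 25 (1S,2Z,4E,9S)-9-hydroxy-2-isopropyl-5,9-dimethylcyclodeca-2,4-dien-1-yl 4-acetoxybenzoate
Product: 26 (1S,2Z,4E,9S)-9-hydroxy-2-isopropyl-5,9-dimethylcyclodeca-2,4-dien-1-yl 4-hydroxybenzoate (target)
Conditions: pyrrolidine (3 equiv), CH2Cl2, 23 °C
Reagents that add atoms: none
Why: Aryl acetates are activated esters that undergo aminolysis at room temperature, whereas the hindered secondary benzoate, further deactivated once the para oxygen is free, and the tertiary alcohol should be inert.

**Compound list**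

1 | (S)-4-(tert-butyldimethylsilyloxy)cyclohex-2-en-1-one | O=C1C=C[C@@H](O[Si](C)(C)C(C)(C)C)CC1 | starting material
2 | sodium (S)-4-(tert-butyldimethylsilyloxy)cyclohexa-1,5-dien-1-olate | [Na+].[O-]C1=CC[C@H](O[Si](C)(C)C(C)(C)C)C=C1 | intermediate (not isolated)
3 | (4S,6S)-4-(tert-butyldimethylsilyloxy)-6-hydroxycyclohex-2-en-1-one | O=C1C=C[C@@H](O[Si](C)(C)C(C)(C)C)C[C@@H]1O | intermediate
4 | (4S,6S)-4-(tert-butyldimethylsilyloxy)-6-(triisopropylsilyloxy)cyclohex-2-en-1-one | O=C1C=C[C@@H](O[Si](C)(C)C(C)(C)C)C[C@@H]1O[Si](C(C)C)(C(C)C)C(C)C | intermediate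
5 | 2-bromopropene | C=C(C)Br | starting material
6 | 2-propenyllithium | [Li]C(C)=C | intermediate (not isolated)
7 | lithium di(2-propenyl)cuprate | [Li+].C=C(C)[Cu-]C(C)=C | intermediate (not isolated)
8 | lithium (3R,4S,6S)-4-(tert-butyldimethylsilyloxy)-3-(prop-1-en-2-yl)-6-(triisopropylsilyloxy)cyclohex-1-en-1-olate | [Li+].[O-]C1=C[C@H](C(C)=C)[C@@H](O[Si](C)(C)C(C)(C)C)C[C@@H]1O[Si](C(C)C)(C(C)C)C(C)C | intermediate (not isolated)
9 | (3R,4S,6S)-4-(tert-butyldimethylsilyloxy)-3-(prop-1-en-2-yl)-6-(triisopropylsilyloxy)cyclohex-1-en-1-yl trifluoromethanesulfonate | O=S(=O)(OC1=C[C@H](C(C)=C)[C@@H](O[Si](C)(C)C(C)(C)C)C[C@@H]1O[Si](C(C)C)(C(C)C)C(C)C)C(F)(F)F | intermediate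
10 | isopropylzinc bromide | CC(C)[Zn]Br | starting material
11 | tert-butyl{[(1S,2R,5S)-4-isopropyl-2-(prop-1-en-2-yl)-5-(triisopropylsilyloxy)cyclohex-3-en-1-yl]oxy}dimethylsilane | CC(C)C1=C[C@H](C(C)=C)[C@@H](O[Si](C)(C)C(C)(C)C)C[C@@H]1O[Si](C(C)C)(C(C)C)C(C)C | intermediate
12 | (1S,2R,5S)-4-isopropyl-2-(prop-1-en-2-yl)-5-(triisopropylsilyloxy)cyclohex-3-en-1-ol | CC(C)C1=C[C@H](C(C)=C)[C@@H](O)C[C@@H]1O[Si](C(C)C)(C(C)C)C(C)C | intermediate
13 | (2R,5S)-4-isopropyl-2-(prop-1-en-2-yl)-5-(triisopropylsilyloxy)cyclohex-3-en-1-one | CC(C)C1=C[C@H](C(C)=C)C(=O)C[C@@H]1O[Si](C(C)C)(C(C)C)C(C)C | intermediate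
14 | vinylmagnesium bromide | C=C[Mg]Br | starting material
15 | vinylcerium dichloride | C=C[Ce](Cl)Cl | intermediate (not isolated)
16 | (1S,2R,5S)-4-isopropyl-2-(prop-1-en-2-yl)-5-(triisopropylsilyloxy)-1-vinylcyclohex-3-en-1-ol (vinyl and isopropenyl trans, OTIPS cis to isopropenyl) | C=C[C@@]1(O)C[C@H](O[Si](C(C)C)(C(C)C)C(C)C)C(C(C)C)=C[C@@H]1C(C)=C | intermediate
17 | potassium alkoxide of 16 | [K+].C=C[C@@]1([O-])C[C@H](O[Si](C(C)C)(C(C)C)C(C)C)C(C(C)C)=C[C@@H]1C(C)=C | intermediate (not isolated)
18 | potassium enolate of 19 (C7–O−, C7=C8, C6 and C9 trans) | [K+].C/C1=C\C=C(\C(C)C)[C@@H](O[Si](C(C)C)(C(C)C)C(C)C)C/C([O-])=C/CC1 | intermediate (not isolated)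
19 | (5E,7Z,9S)-8-isopropyl-5-methyl-9-(triisopropylsilyloxy)cyclodeca-5,7-dien-1-one | C/C1=C\C=C(\C(C)C)[C@@H](O[Si](C(C)C)(C(C)C)C(C)C)CC(=O)CCC1 | intermediate
20 | (5E,7Z,9S)-9-hydroxy-8-isopropyl-5-methylcyclodeca-5,7-dien-1-one | C/C1=C\C=C(\C(C)C)[C@@H](O)CC(=O)CCC1 | intermediate
21 | methylmagnesium bromide | C[Mg]Br | starting material
22 | bromomagnesium alkoxide of 20, chelated to the C7 carbonyl | C/C1=C\C=C(\C(C)C)[C@@H](O[Mg]Br)CC(=O)CCC1 | intermediate (not isolated)
23 | (1S,3S,4Z,6E)-4-isopropyl-1,7-dimethylcyclodeca-4,6-diene-1,3-diol | C/C1=C\C=C(\C(C)C)[C@@H](O)C[C@@](C)(O)CCC1 | intermediate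
24 | 4-acetoxybenzoyl chloride | CC(=O)Oc1ccc(cc1)C(=O)Cl | starting material
25 | (1S,2Z,4E,9S)-9-hydroxy-2-isopropyl-5,9-dimethylcyclodeca-2,4-dien-1-yl 4-acetoxybenzoate | C/C1=C\C=C(\C(C)C)[C@@H](OC(=O)c2ccc(OC(C)=O)cc2)C[C@@](C)(O)CCC1 | intermediate
26 | (1S,2Z,4E,9S)-9-hydroxy-2-isopropyl-5,9-dimethylcyclodeca-2,4-dien-1-yl 4-hydroxybenzoate | C/C1=C\C=C(\C(C)C)[C@@H](OC(=O)c2ccc(O)cc2)C[C@@](C)(O)CCC1 | target

Total step count: 12. Longest linear sequence: 12 steps (1 → 26).

**Steps most likely to fail**

1. **Step 8.**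
   - What may go wrong: the doubly allylic C2–C7 bond may cleave heterolytically (pentadienyl anion plus vinyl ketone) and re-close without geometric control. A [1,3] shift may intrude. Proton exchange may move the enolate to C6 and expel the silyloxy group.
   - Fallback: the same [3,3] shift without any anion. Setting out from 16, silylation of the tertiary alcohol (TMSOTf, 2,6-lutidine, CH2Cl2, −78 °C) would give the trimethylsilyl ether F1. Heating it in degassed toluene in a base-washed sealed tube (about 180–200 °C) would trigger the thermal siloxy-Cope rearrangement to the ring-expanded trimethylsilyl enol ether F2. Brief treatment with citric acid in aqueous THF at 0 °C would release the ketone and rejoin the route at 19.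

2. **Step 10.**
   - What may go wrong: addition may bypass the chelate, giving poor facial selectivity. The medium-ring ketone may be enolised instead of attacked. The magnesium aldolate may open by retro-aldol cleavage.
   - Fallback: form the C7–O bond from an oxygen tethered to C5, instead of the C7–CH3 bond. Setting out from 19, Petasis methylenation (Cp2TiMe2, toluene, 70 °C) would give the exocyclic alkene F3. TBAF in THF would then give the homoallylic alcohol F4; with no carbonyl left, basic fluoride is harmless. Oxymercuration through the acetone hemiketal (acetone, Hg(OAc)Cl, Yb(OTf)3 cat., 0 °C) would give the chloromercurio acetonide F5.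
   - Why this should be selective: 1,1-disubstituted alkenes are the fastest class in oxymercuration, and a six-membered dioxane can bridge C5 and C7 of the ten-membered ring only in the cis sense.
   - Return to the route: demercuration (NaBH4, aq NaOH) would turn CH2HgCl into the C7 methyl group of the acetonide F6, and PPTS in MeOH would free the diol, rejoining at 23.

3. **Step 7.**
   - What may go wrong: deprotonation of the ketone at C2 or C6 by the vinyl nucleophile. This would be followed by double-bond migration, epimerisation at C2, or loss of the silyloxy group with aromatisation.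
   - Fallback: a much less basic and slimmer sp nucleophile. Setting out from 13, ethynylmagnesium bromide (THF, −78 → −40 °C) would give the ethynyl carbinol F7 by the same top-face attack. Semihydrogenation (H2, Pd/CaCO3 poisoned with Pb(OAc)2, quinoline, EtOAc) would reduce the alkyne to the vinyl group, rejoining at 16.

**Further compounds**

F1 | step 8 | {[(1S,2R,5S)-4-isopropyl-2-(prop-1-en-2-yl)-5-(triisopropylsilyloxy)-1-vinylcyclohex-3-en-1-yl]oxy}trimethylsilane | C=C[C@@]1(O[Si](C)(C)C)C[C@H](O[Si](C(C)C)(C(C)C)C(C)C)C(C(C)C)=C[C@@H]1C(C)=C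
F2 | step 8 | trimethylsilyl enol ether of 19 (C7–OTMS, C7=C8 with C6 and C9 trans) | C/C1=C\C=C(\C(C)C)[C@@H](O[Si](C(C)C)(C(C)C)C(C)C)C/C(O[Si](C)(C)C)=C/CC1
F3 | step 10 | {[(1S,2Z,4E)-2-isopropyl-5-methyl-9-methylidenecyclodeca-2,4-dien-1-yl]oxy}triisopropylsilane | C/C1=C\C=C(\C(C)C)[C@@H](O[Si](C(C)C)(C(C)C)C(C)C)CC(=C)CCC1
F4 | step 10 | (1S,2Z,4E)-2-isopropyl-5-methyl-9-methylidenecyclodeca-2,4-dien-1-ol | C/C1=C\C=C(\C(C)C)[C@@H](O)CC(=C)CCC1
F5 | step 10 | acetonide bridging C5–O and C7–O (cis) with a chloromercuriomethyl group on C7 | C/C1=C\C=C(\C(C)C)[C@@H]2C[C@](C[Hg]Cl)(CCC1)OC(C)(C)O2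
F6 | step 10 | acetonide of diol 23 (cis, C5 S, C7 S) | C/C1=C\C=C(\C(C)C)[C@@H]2C[C@](C)(CCC1)OC(C)(C)O2
F7 | step 7 | (1R,2R,5S)-1-ethynyl-4-isopropyl-2-(prop-1-en-2-yl)-5-(triisopropylsilyloxy)cyclohex-3-en-1-ol | C#C[C@@]1(O)C[C@H](O[Si](C(C)C)(C(C)C)C(C)C)C(C(C)C)=C[C@@H]1C(C)=C
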